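## Retrosynthetic overview

1. Flavan **8** ⇒ 2H-chromene **7**: the C3–C4 single bond is traced back to a C3=C4 alkene, so the last step is an alkene saturation.
2. **7** ⇒ aryl propargyl ether **6**: ring C is opened at C4–C4a. Forward, a gold-catalysed 6-endo-dig hydroarylation closes ring C, the only ring built; rings A and B are bought.
3. **6** ⇒ carbonate **4** + phenol **5**: the C2–O1 bond is made by a copper-catalysed asymmetric propargylic etherification, which sets C2 as (S).
4. **4** ⇒ aldehyde **1** + ethynyl Grignard **2**, followed by Boc carbonate formation.
5. Feature: in ring A, C4a is the only unsubstituted carbon ortho to O1 (C8 carries OMe) and lies para to the C7 methoxy. The carbon that must bond to C4 is therefore the single free, most nucleophilic ortho site of a 2,3-dimethoxyphenyl ether, and C2 only has to be carried through.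

Key step: step 4

Remark (assumption): which antipode of Ph-pybox leads to (S)-**6** is settled in a pilot run of step 3 with both commercial antipodes, and the assignment is secured by comparison with **6** from the inversion route given as fallback for step 3.

## Route

Step 1
Reactants: 1 3,4,5-trimethoxybenzaldehyde; 2 ethynylmagnesium bromide
Product: 3 rac-1-(3,4,5-trimethoxyphenyl)prop-2-yn-1-ol
Conditions: HC≡CMgBr (1.3 equiv, 0.5 M in THF), THF, 0 °C → rt; then sat. aq. NH4Cl
Reagents that add atoms: none
Why: Grignard addition of an alkynyl nucleophile to a non-enolisable aromatic aldehyde is fast and clean; the carbinol centre is deliberately formed as the racemate because step 3 is stereoconvergent.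

Step 2
Reactants: 3 rac-1-(3,4,5-trimethoxyphenyl)prop-2-yn-1-ol
Product: 4 rac-tert-butyl 1-(3,4,5-trimethoxyphenyl)prop-2-yn-1-yl carbonate
Conditions: Boc2O (1.2 equiv), DMAP (5 mol%), CH2Cl2, 0 °C → rt; chromatography on Et3N-deactivated silica
Reagents that add atoms: di-tert-butyl dicarbonate, CC(C)(C)OC(=O)OC(=O)OC(C)(C)C
Why: DMAP-catalysed O-tert-butoxycarbonylation of a secondary alcohol installs a leaving group that, on ionisation, releases CO2 and tert-butoxide, a non-nucleophilic internal base for the phenol in step 3; no stereocentre is set.

Step 3
Reactants: 4 rac-tert-butyl 1-(3,4,5-trimethoxyphenyl)prop-2-yn-1-yl carbonate; 5 2,3-dimethoxyphenol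
Product: 6 (S)-1,2-dimethoxy-3-{[1-(3,4,5-trimethoxyphenyl)prop-2-yn-1-yl]oxy}benzene
Conditions: Cu(OTf)·½C6H6 (5 mol%), Ph-pybox (10 mol%, antipode per the remark), iPr2NEt (1.2 equiv), 5 (1.5 equiv), ClCH2CH2Cl, −20 → 0 °C; excess 5 removed with 1 M NaOH
Reagents that add atoms: none
Why: This is a copper(I)–pybox-catalysed enantioselective propargylic substitution, known for 1-aryl propargylic esters with phenols: the copper acetylide of 4 expels the carbonate to give a copper allenylidene common to both enantiomers of 4, and the phenoxide of 5 attacks its γ-carbon on the face left open by the ligand, so C2 is set under catalyst control and the whole racemate is used.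

Step 4
Reactants: 6 (S)-1,2-dimethoxy-3-{[1-(3,4,5-trimethoxyphenyl)prop-2-yn-1-yl]oxy}benzene
Product: 7 (S)-7,8-dimethoxy-2-(3,4,5-trimethoxyphenyl)-2H-chromene
Conditions: Ph3PAuNTf2 (2 mol%), CH2Cl2, 0 °C → rt; Et3N quench, filtration through basic alumina
Reagents that add atoms: none
Why: Cationic gold(I) coordinates the terminal alkyne of 6, the ring-A carbon ortho to the ether oxygen attacks the terminal alkyne carbon anti to gold, and rearomatisation of the Wheland intermediate followed by protodeauration of the vinylgold species releases the C3=C4 alkene and the catalyst. This is the gold(I)-catalysed intramolecular Friedel–Crafts-type alkyne hydroarylation of aryl propargyl ethers to 2H-chromenes, a known reaction class that includes ethers substituted at the propargylic carbon. Ring C closes in the 6-endo-dig mode, forming C4–C4a; the 5-exo-dig alternative (attack on the internal carbon to a 3-methylene-2,3-dihydrobenzofuran) is disfavoured for terminal aryl propargyl ethers under gold(I). No stereocentre is formed, and C2 keeps its configuration because none of its four bonds is touched. The step needs site selectivity on ring A, which the substitution pattern fixes (the other ortho position carries OMe and the attacking carbon is para to a methoxy group), and an intact propargylic C–O bond, which is favoured by the soft π-acid free of Brønsted acid, the low temperature, the short contact time and the only moderate cation stabilisation by the 3,4,5-trimethoxyphenyl group, whose 4-OMe is twisted out of conjugation. Quenching with Et3N before concentration should protect the electron-rich chromene from acid-induced oligomerisation.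

Step 5
Reactants: 7 (S)-7,8-dimethoxy-2-(3,4,5-trimethoxyphenyl)-2H-chromene
Product: 8 (2S)-7,8,3',4',5'-pentamethoxyflavan
Conditions: 2-O2NC6H4SO2NHNH2 (NBSH, 5 equiv in portions), Et3N, CH2Cl2, rt
Reagents that add atoms: none
Why: In this diimide reduction, HN=NH released from NBSH transfers two hydrogens suprafacially to the cis-disubstituted C3=C4 bond through a cyclic transition state without any metal, so the benzylic C2–O bond cannot be hydrogenolysed, the double bond cannot migrate towards C2, and the C2 stereocentre is untouched.

The enantiomeric purity would be followed by chiral HPLC at 6, 7 and 8.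

## Compound list

1 | 3,4,5-trimethoxybenzaldehyde | COc1cc(C=O)cc(OC)c1OC | starting material
2 | ethynylmagnesium bromide | C#C[Mg]Br | starting material
3 | rac-1-(3,4,5-trimethoxyphenyl)prop-2-yn-1-ol | COc1cc(C(O)C#C)cc(OC)c1OC | intermediate
4 | rac-tert-butyl 1-(3,4,5-trimethoxyphenyl)prop-2-yn-1-yl carbonate | COc1cc(C(OC(=O)OC(C)(C)C)C#C)cc(OC)c1OC | intermediate
5 | 2,3-dimethoxyphenol | COc1cccc(O)c1OC | starting material
6 | (S)-1,2-dimethoxy-3-{[1-(3,4,5-trimethoxyphenyl)prop-2-yn-1-yl]oxy}benzene | COc1cc([C@@H](Oc2cccc(OC)c2OC)C#C)cc(OC)c1OC | intermediate
7 | (S)-7,8-dimethoxy-2-(3,4,5-trimethoxyphenyl)-2H-chromene | COc1cc([C@@H]2C=Cc3ccc(OC)c(OC)c3O2)cc(OC)c1OC | intermediate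
8 | (2S)-7,8,3',4',5'-pentamethoxyflavan | COc1cc([C@@H]2CCc3ccc(OC)c(OC)c3O2)cc(OC)c1OC | target

## Step count

Total steps: 5. Longest linear sequence: 5 (1 → 3 → 4 → 6 → 7 → 8).

## Steps most likely to fail

**Step 4 (key step).** The propargylic C2–O bond may ionise, or the electron-rich product may oligomerise under the cationic gold conditions; either would erode the configuration at C2 or consume the chromene. The fallback sets out from 6 and makes the same C4–C4a bond by a metal-free, iodonium-induced 6-endo-dig iodoarylation (I2, NaHCO3, MeNO2, rt; ICl, CH2Cl2, −78 °C if the terminal alkyne reacts sluggishly). This should give (2R)-3-iodo-7,8-dimethoxy-2-(3,4,5-trimethoxyphenyl)-2H-chromene F1, which has the same spatial arrangement at C2 as 7; the descriptor changes only because C3 now bears iodine. Radical hydrodeiodination (Bu3SnH, AIBN, PhH, 80 °C) would then come back to the route at 7.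

**Step 3.** The electron-rich phenol may be alkylated at carbon (Friedel–Crafts attack of C4 or C6 of 5 on the copper allenylidene) in competition with O-alkylation, or the enantiomeric ratio may be insufficient. The fallback sets out from racemic alcohol 3. Lipase-mediated kinetic resolution (immobilised Candida antarctica lipase B, vinyl acetate, MTBE, rt) should acylate the (R)-alcohol, taking aryl as the large and ethynyl as the medium group in the empirical size rule for secondary alcohols, to give (R)-1-(3,4,5-trimethoxyphenyl)prop-2-yn-1-yl acetate F2. Methanolysis (K2CO3, MeOH, 0 °C) would give (R)-1-(3,4,5-trimethoxyphenyl)prop-2-yn-1-ol F3, whose configuration would be confirmed through its MTPA esters. A Mitsunobu reaction with 5 (PPh3, DIAD, PhMe, 0 °C) should then proceed with inversion at the carbinol carbon and come back to the route at 6.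

**Step 5.** Conversion may stay incomplete because diimide disproportionates faster than it adds to the aryl-conjugated C3=C4 bond. The fallback sets out from 7 and uses catalytic hydrogenation (H2 1 atm, 5% Pd/C, EtOAc, rt), stopped after uptake of one equivalent so that neither C2–O hydrogenolysis nor double-bond migration towards C2 sets in. RhCl(PPh3)3 in PhH/EtOH is the homogeneous alternative. This leads directly to 8 and makes no new compound (F0).

## Further compounds

F1 | step 4 | (2R)-3-iodo-7,8-dimethoxy-2-(3,4,5-trimethoxyphenyl)-2H-chromene | COc1cc([C@@H]2C(I)=Cc3ccc(OC)c(OC)c3O2)cc(OC)c1OC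
F2 | step 3 | (R)-1-(3,4,5-trimethoxyphenyl)prop-2-yn-1-yl acetate | COc1cc([C@H](OC(C)=O)C#C)cc(OC)c1OC
F3 | step 3 | (R)-1-(3,4,5-trimethoxyphenyl)prop-2-yn-1-ol | COc1cc([C@H](O)C#C)cc(OC)c1OC
F0 | step 5 | none | none
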